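**Plan**

Core numbering: C1 benzoyl bridgehead, C2 enol carbon, C3, C4 ketone, C5 prenyl bridgehead, C6 CMe2, C7, C8 CH2, C9 bridge ketone; ring A = C1–C8–C7–C6–C5–C9, ring B = C1–C2–C3–C4–C5–C9.
Retrosynthesis: O4 is methylated and the C7 prenyl is cut back to formyl (two C=C bonds); then C1–C8 is cut (Michael addition), then C5–C6 (Claisen shift from the C9 oxygen), then the aryl ether and both aryl–prenyl bonds.
Forward: ring B is the phloroglucinol ring of 2,4,6-trihydroxybenzophenone; it is C-prenylated, dearomatised at C5 by the [3,3] shift, and ring A closes last through C1–C8.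
Enabling feature: the benzoyl sits on bridgehead C1 and the only non-bridgehead prenyl on C3. Of the two ring-B carbons that can reach C8 (C1 across C9, C3 across C4), only acyl-bearing C1 must bond, and holding O4 as a methyl enol ether leaves C1 as the sole enolate carbon.
Stereochemistry: C5 from a ligand-controlled Claisen rearrangement; C1 follows from C5 because the C6–C7–C8 bridge spans only one ring face; C7 by equilibration of the aldehyde to the exo (equatorial) position.

Key step: step 9

Assumption: 1,3-dicarbonyl enols are written as one tautomer (12 as the C9 enol, 17 as the C2 enol); descriptors refer to the tautomer written, and bicyclic compounds are named with the core numbering.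
Assumption: the ligand enantiomer is chosen by trial to direct the allyl terminus to the face of C5 that gives (6R)-11.
Assumption: 14 is expected as an E/Z mixture (E isomer written); both isomers converge in step 11.

**Step 1**
Reactants: 1 2,4,6-trihydroxybenzophenone; 2 prenyl bromide (1-bromo-3-methylbut-2-ene)
Product: 3 2,4,6-trihydroxy-3,5-bis(3-methylbut-2-enyl)benzophenone
Conditions: 2 (2 equiv), 10% aq. KOH, 0 °C
Reagents that add atoms: none
Why: In aqueous base the phloroglucinol polyanion is alkylated at carbon, so both free ring positions should take a prenyl group (C-alkylation of an acylphloroglucinol, a known preparation of this compound).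

**Step 2**
Reactants: 3 2,4,6-trihydroxy-3,5-bis(3-methylbut-2-enyl)benzophenone
Product: 4 2,6-dihydroxy-4-methoxy-3,5-bis(3-methylbut-2-enyl)benzophenone
Conditions: Me2SO4 (1.05 equiv), K2CO3, acetone, 23 °C
Reagents that add atoms: dimethyl sulfate, COS(=O)(=O)OC
Why: The 4-hydroxyl, para to the benzoyl group, is the most acidic and the only one not hydrogen-bonded to the ketone, so one equivalent of a hard methylating agent should give the 4-O-methyl ether (selective phenol O-methylation).

**Step 3**
Reactants: 5 diethyl isopropylidenemalonate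
Product: 6 2-(propan-2-ylidene)propane-1,3-diol
Conditions: i-Bu2AlH (4.4 equiv), CH2Cl2, −78 → 0 °C; aq. potassium sodium tartrate work-up
Reagents that add atoms: none
Why: i-Bu2AlH reduces both conjugated esters in the 1,2 sense at low temperature without conjugate reduction, giving the allylic diol (ester reduction).

**Step 4**
Reactants: 6 2-(propan-2-ylidene)propane-1,3-diol
Product: 7 2-(hydroxymethyl)-3-methylbut-2-enal
Conditions: activated MnO2 (excess), CH2Cl2, 23 °C
Reagents that add atoms: none
Why: MnO2 oxidises one of the two equivalent allylic hydroxymethyl groups and should then stop, because the remaining alcohol is allylic to an electron-poor enal double bond (chemoselective allylic oxidation).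

**Step 5**
Reactants: 7 2-(hydroxymethyl)-3-methylbut-2-enal
Product: 8 2-(bromomethyl)-3-methylbut-2-enal
Conditions: PBr3 (0.4 equiv), Et2O, 0 °C
Reagents that add atoms: phosphorus tribromide, BrP(Br)Br
Why: Bromide displaces the phosphite ester of the primary allylic alcohol, as in the preparation of 2-(bromomethyl)acrylates, and the symmetric CMe2 terminus leaves no alkene geometry to lose.

**Step 6**
Reactants: 4 2,6-dihydroxy-4-methoxy-3,5-bis(3-methylbut-2-enyl)benzophenone; 8 2-(bromomethyl)-3-methylbut-2-enal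
Product: 9 2-{[2-benzoyl-3-hydroxy-5-methoxy-4,6-bis(3-methylbut-2-enyl)phenoxy]methyl}-3-methylbut-2-enal
Conditions: 8 (1.1 equiv), K2CO3 (1.2 equiv), acetone, 0 → 23 °C
Reagents that add atoms: none
Why: One of the two equivalent ortho-phenoxides displaces the primary allylic bromide (Williamson ether synthesis); the second hydroxyl is then locked in a hydrogen bond to the ketone and reacts far more slowly, and attack at the fully substituted alkene terminus is sterically excluded.

**Step 7**
Reactants: 9 2-{[2-benzoyl-3-hydroxy-5-methoxy-4,6-bis(3-methylbut-2-enyl)phenoxy]methyl}-3-methylbut-2-enal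
Product: 10 2-{[2-benzoyl-3-(tert-butyldimethylsilyloxy)-5-methoxy-4,6-bis(3-methylbut-2-enyl)phenoxy]methyl}-3-methylbut-2-enal
Conditions: TBSCl, imidazole, DMF, 23 °C
Reagents that add atoms: tert-butyldimethylsilyl chloride, CC(C)(C)[Si](C)(C)Cl
Why: Silylation of the remaining chelated phenol removes the acidic proton that would bind copper and frees the benzoyl oxygen to chelate together with the allyl ether oxygen (silyl ether formation).

**Step 8**
Reactants: 10 2-{[2-benzoyl-3-(tert-butyldimethylsilyloxy)-5-methoxy-4,6-bis(3-methylbut-2-enyl)phenoxy]methyl}-3-methylbut-2-enal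
Product: 12 (4S)-2-benzoyl-3-hydroxy-5-methoxy-4,6-bis(3-methylbut-2-enyl)-4-(3-formyl-2-methylbut-3-en-2-yl)cyclohexa-2,5-dien-1-one (C5-quaternary enol), via silyl dienone 11 (not isolated)
Conditions: Cu(OTf)2 (20 mol %), 2,2′-(propane-2,2-diyl)bis(4-tert-butyl-4,5-dihydrooxazole) (22 mol %, the enantiomer that gives (6R)-11), 4 Å MS, CH2Cl2, −20 → 23 °C; then 1 M aq. HCl, THF, 0 °C
Reagents that add atoms: none
Why: Proposed new method: a chiral divalent-copper bis(oxazoline) Lewis acid, held in a six-membered chelate between the benzoyl oxygen and the aryl ether oxygen, should polarise the O–CH2 bond and accelerate a concerted [3,3] shift of the 2-formylprenyl group to the prenylated ortho carbon C5 rather than to the electron-poorer acyl-bearing C1, so that the CMe2 terminus forms C5–C6 and the ligand decides which ring face is attacked, which sets C5; the 2-formyl group disfavours ionisation to an allyl cation, the silyl ether keeps the product non-acidic so that it should not sequester copper, and the closest known reactions are the copper bis(oxazoline)-catalysed Claisen rearrangement of 2-alkoxycarbonyl allyl vinyl ethers and the chiral-Lewis-acid-catalysed dearomative Claisen rearrangement of allyl 2-naphthyl ethers bearing a chelating carbonyl next to the ether oxygen; dilute acid then hydrolyses the labile silyl enol ether 11 to the hydrogen-bonded enol 12.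

**Step 9**
Reactants: 12 (4S)-2-benzoyl-3-hydroxy-5-methoxy-4,6-bis(3-methylbut-2-enyl)-4-(3-formyl-2-methylbut-3-en-2-yl)cyclohexa-2,5-dien-1-one
Product: 13 (1R,5R,7R)-1-benzoyl-4-methoxy-6,6-dimethyl-3,5-bis(3-methylbut-2-enyl)-2,9-dioxobicyclo[3.3.1]non-3-ene-7-carbaldehyde
Conditions: K2CO3 (0.3 equiv), MeCN, 23 → 40 °C
Reagents that add atoms: none
Why: Carbonate removes the enol proton to give a triketonate spread over C1 and the C2, C9 and benzoyl oxygens; C1 adds to C8, the methylene terminus of the 2-formylallyl unit held over the ring by C6, and hydrogen carbonate protonates the resulting aldehyde enolate at C7 (intramolecular Michael addition). The closest known reaction is the base-mediated annulation of dearomatised acylphloroglucinols onto 2-substituted acroleins to give 7-formylbicyclo[3.3.1]nonanes, which so far runs through a prenyl-bearing ring carbon, so bonding through the acyl-bearing carbon is the less explored site. Ring A (C1–C8–C7–C6–C5–C9) closes 6-endo-trig, with the C7=C8 bond inside the new ring, through a chair. C1 is set by C5, since the three-carbon bridge can reach C1 only on the ring face that already carries C6, and C7 is set under thermodynamic control, the formyl group epimerising through its enolate to the exo (equatorial) position away from the C2–C3–C4 bridge. The step needs C1, not C3 or an enolate oxygen, to bond: C3 is the alpha carbon of the C4 methyl enol ether and carries no enolate charge, and closure through the C9 oxygen is a reversible oxa-Michael addition that should drain into the C–C bonded product. The base is kept below one equivalent so that the neutral, non-acidic product does not compete with a stoichiometric triketonate salt of the precursor.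

**Step 10**
Reactants: 13 (1R,5R,7R)-1-benzoyl-4-methoxy-6,6-dimethyl-3,5-bis(3-methylbut-2-enyl)-2,9-dioxobicyclo[3.3.1]non-3-ene-7-carbaldehyde
Product: 14 (1R,5R,7S)-1-benzoyl-4-methoxy-7-[(E)-2-methoxyethenyl]-6,6-dimethyl-3,5-bis(3-methylbut-2-enyl)bicyclo[3.3.1]non-3-ene-2,9-dione
Conditions: Ph3P(CH2OMe)Cl (1.5 equiv), KN(SiMe3)2 (1.4 equiv), THF, 0 °C; then 13, −78 → 0 °C
Reagents that add atoms: (methoxymethyl)triphenylphosphonium chloride, COC[P+](c1ccccc1)(c1ccccc1)c1ccccc1.[Cl-]
Why: The non-stabilised methoxymethylene ylide should add to the aldehyde far faster than to the C9 ketone, the bridgehead benzoyl ketone or the vinylogous ester carbonyl, all flanked by quaternary carbons, and at −78 °C addition should outrun deprotonation at C7 (Wittig olefination; C7 is not touched).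

**Step 11**
Reactants: 14 (1R,5R,7S)-1-benzoyl-4-methoxy-7-[(E)-2-methoxyethenyl]-6,6-dimethyl-3,5-bis(3-methylbut-2-enyl)bicyclo[3.3.1]non-3-ene-2,9-dione
Product: 15 2-[(1R,5R,7S)-1-benzoyl-4-methoxy-6,6-dimethyl-3,5-bis(3-methylbut-2-enyl)-2,9-dioxobicyclo[3.3.1]non-3-en-7-yl]acetaldehyde
Conditions: 2 M aq. HCl, THF, 23 °C
Reagents that add atoms: water, O
Why: C-protonation of the simple enol ether and loss of methanol from the hemiacetal is much faster than hydrolysis of the C4 vinylogous ester, and the prenyl alkenes tolerate dilute acid at room temperature (enol ether hydrolysis).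

**Step 12**
Reactants: 15 2-[(1R,5R,7S)-1-benzoyl-4-methoxy-6,6-dimethyl-3,5-bis(3-methylbut-2-enyl)-2,9-dioxobicyclo[3.3.1]non-3-en-7-yl]acetaldehyde
Product: 16 (1R,5R,7R)-1-benzoyl-4-methoxy-6,6-dimethyl-3,5,7-tris(3-methylbut-2-enyl)bicyclo[3.3.1]non-3-ene-2,9-dione
Conditions: i-PrPPh3I, n-BuLi, THF, 0 °C; then 15, −78 → 23 °C
Reagents that add atoms: isopropyltriphenylphosphonium iodide, CC(C)[P+](c1ccccc1)(c1ccccc1)c1ccccc1.[I-]
Why: The isopropylidene ylide converts the unhindered side-chain aldehyde into the third prenyl group while the hindered ketones do not compete (Wittig olefination).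

**Step 13**
Reactants: 16 (1R,5R,7R)-1-benzoyl-4-methoxy-6,6-dimethyl-3,5,7-tris(3-methylbut-2-enyl)bicyclo[3.3.1]non-3-ene-2,9-dione
Product: 17 (1S,5R,7R)-1-benzoyl-2-hydroxy-6,6-dimethyl-3,5,7-tris(3-methylbut-2-enyl)bicyclo[3.3.1]non-2-ene-4,9-dione (CNP0284108.1)
Conditions: LiCl, DMSO, 120 °C; then 1 M aq. HCl
Reagents that add atoms: none
Why: Chloride attacks the methyl group of the vinylogous ester in an SN2 dealkylation, releasing the stabilised diketonate, which gives the enolised dione on acidification (Krapcho-type demethylation; no stereocentre is affected).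

**Compound list**

1 | 2,4,6-trihydroxybenzophenone | O=C(c1ccccc1)c1c(O)cc(O)cc1O | starting material
2 | prenyl bromide (1-bromo-3-methylbut-2-ene) | CC(C)=CCBr | starting material
3 | 2,4,6-trihydroxy-3,5-bis(3-methylbut-2-enyl)benzophenone | O=C(c1ccccc1)c1c(O)c(CC=C(C)C)c(O)c(CC=C(C)C)c1O | intermediate
4 | 2,6-dihydroxy-4-methoxy-3,5-bis(3-methylbut-2-enyl)benzophenone | COc1c(CC=C(C)C)c(O)c(C(=O)c2ccccc2)c(O)c1CC=C(C)C | intermediate
5 | diethyl isopropylidenemalonate | CCOC(=O)C(=C(C)C)C(=O)OCC | starting material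
6 | 2-(propan-2-ylidene)propane-1,3-diol | CC(C)=C(CO)CO | intermediate
7 | 2-(hydroxymethyl)-3-methylbut-2-enal | CC(C)=C(CO)C=O | intermediate
8 | 2-(bromomethyl)-3-methylbut-2-enal | CC(C)=C(CBr)C=O | intermediate
9 | 2-{[2-benzoyl-3-hydroxy-5-methoxy-4,6-bis(3-methylbut-2-enyl)phenoxy]methyl}-3-methylbut-2-enal | COc1c(CC=C(C)C)c(O)c(C(=O)c2ccccc2)c(OCC(C=O)=C(C)C)c1CC=C(C)C | intermediate
10 | 2-{[2-benzoyl-3-(tert-butyldimethylsilyloxy)-5-methoxy-4,6-bis(3-methylbut-2-enyl)phenoxy]methyl}-3-methylbut-2-enal | COc1c(CC=C(C)C)c(O[Si](C)(C)C(C)(C)C)c(C(=O)c2ccccc2)c(OCC(C=O)=C(C)C)c1CC=C(C)C | intermediate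
11 | (6R)-2-benzoyl-3-(tert-butyldimethylsilyloxy)-5-methoxy-4,6-bis(3-methylbut-2-enyl)-6-(3-formyl-2-methylbut-3-en-2-yl)cyclohexa-2,4-dien-1-one (silyl dienone) | CC(C)=CCC1=C(OC)[C@@](CC=C(C)C)(C(C)(C)C(=C)C=O)C(=O)C(C(=O)c2ccccc2)=C1O[Si](C)(C)C(C)(C)C | intermediate
12 | (4S)-2-benzoyl-3-hydroxy-5-methoxy-4,6-bis(3-methylbut-2-enyl)-4-(3-formyl-2-methylbut-3-en-2-yl)cyclohexa-2,5-dien-1-one | CC(C)=CCC=1C(=O)C(C(=O)c2ccccc2)=C(O)[C@](CC=C(C)C)(C(C)(C)C(=C)C=O)C=1OC | intermediate
13 | (1R,5R,7R)-1-benzoyl-4-methoxy-6,6-dimethyl-3,5-bis(3-methylbut-2-enyl)-2,9-dioxobicyclo[3.3.1]non-3-ene-7-carbaldehyde | CC(C)=CCC=1C(=O)[C@]2(C(=O)c3ccccc3)C[C@@H](C=O)C(C)(C)[C@](CC=C(C)C)(C=1OC)C2=O | intermediate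
14 | (1R,5R,7S)-1-benzoyl-4-methoxy-7-[(E)-2-methoxyethenyl]-6,6-dimethyl-3,5-bis(3-methylbut-2-enyl)bicyclo[3.3.1]non-3-ene-2,9-dione | CC(C)=CCC=1C(=O)[C@]2(C(=O)c3ccccc3)C[C@@H](/C=C/OC)C(C)(C)[C@](CC=C(C)C)(C=1OC)C2=O | intermediate
15 | 2-[(1R,5R,7S)-1-benzoyl-4-methoxy-6,6-dimethyl-3,5-bis(3-methylbut-2-enyl)-2,9-dioxobicyclo[3.3.1]non-3-en-7-yl]acetaldehyde | CC(C)=CCC=1C(=O)[C@]2(C(=O)c3ccccc3)C[C@@H](CC=O)C(C)(C)[C@](CC=C(C)C)(C=1OC)C2=O | intermediate
16 | (1R,5R,7R)-1-benzoyl-4-methoxy-6,6-dimethyl-3,5,7-tris(3-methylbut-2-enyl)bicyclo[3.3.1]non-3-ene-2,9-dione | CC(C)=CCC=1C(=O)[C@]2(C(=O)c3ccccc3)C[C@@H](CC=C(C)C)C(C)(C)[C@](CC=C(C)C)(C=1OC)C2=O | intermediate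
17 | (1S,5R,7R)-1-benzoyl-2-hydroxy-6,6-dimethyl-3,5,7-tris(3-methylbut-2-enyl)bicyclo[3.3.1]non-2-ene-4,9-dione | CC(C)=CCC1=C(O)[C@]2(C(=O)c3ccccc3)C[C@@H](CC=C(C)C)C(C)(C)[C@](CC=C(C)C)(C1=O)C2=O | target

**Step count**

Total: 13 steps. Longest linear sequence: 11 steps (5 → 6 → 7 → 8 → 9 → 10 → 12 → 13 → 14 → 15 → 16 → 17); the branch from 1 joins at step 6.

**Steps most likely to fail**

Step 8. The copper complex may fail to turn over or may attack both faces of C5, because substrate and product offer several carbonyl binding sites. On warming, the side chain may also move on from C5 to C3 by a Cope shift. Fallback: from 10, the rearrangement is run thermally (toluene, 110 °C) without catalyst, which should give the racemic silyl dienone F1 and, after the same acidic work-up, the racemic enol F2. Preparative chromatography on a chiral stationary phase (amylose tris(3,5-dimethylphenylcarbamate)) then separates 12 from its enantiomer F3, and the route is rejoined at 12.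

Step 9. The stabilised, hindered triketonate may add too slowly through carbon, so that closure through the C9 oxygen or reversal by retro-Michael opening dominates. Fallback: from 12, the same C1–C8 bond is made by allylic alkylation instead of conjugate addition.
- NaBH4/CeCl3·7H2O (MeOH, −78 °C) should reduce the enal in the 1,2 sense to the allylic alcohol F4 (Luche reduction; the triketone is inert as its enolate).
- Pd(PPh3)4 (zerovalent palladium, THF, 60 °C) should ionise the allylic alcohol with the help of the acidic triketone. The symmetrical 2-substituted π-allyl complex is then captured by C1 to give the 7-methylene bicycle F5 (Tsuji–Trost allylation; O-allylation is reversible under these conditions).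
- 9-BBN should add only to the 1,1-disubstituted alkene, and NaBO3·4H2O then gives the primary alcohol F6 as C7 epimers.
- Dess–Martin periodinane should give 13 together with its C7 epimer F7, which brief treatment with K2CO3 in MeCN converts into 13, where the route is rejoined.

Step 10. The basic ylide may deprotonate C7 instead of adding to the neopentyl-type aldehyde, and the resulting enolate can expel the triketonate and reopen ring A. Fallback: from 13, the chain is extended through a less basic nucleophile.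
- CH2=CHMgBr (THF, −78 °C) should add to the aldehyde to give the allylic alcohol F8 (carbinol epimers).
- Ac2O/DMAP/pyridine gives the acetate F9.
- Pd(PPh3)4 with HCO2NH4 should reduce the allylic acetate with hydride delivery to the substituted terminus, giving the 7-allyl compound F10.
- Cross-metathesis with 2-methyl-2-butene and the second-generation Grubbs catalyst RuCl2(=CHPh)(H2IMes)(PCy3) converts the allyl into the prenyl group and rejoins the route at 16.

**Further compounds**

F1 | step 8 | racemic 2-benzoyl-3-(tert-butyldimethylsilyloxy)-5-methoxy-4,6-bis(3-methylbut-2-enyl)-6-(3-formyl-2-methylbut-3-en-2-yl)cyclohexa-2,4-dien-1-one | CC(C)=CCC1=C(OC)C(CC=C(C)C)(C(C)(C)C(=C)C=O)C(=O)C(C(=O)c2ccccc2)=C1O[Si](C)(C)C(C)(C)C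
F2 | step 8 | racemic 2-benzoyl-3-hydroxy-5-methoxy-4,6-bis(3-methylbut-2-enyl)-4-(3-formyl-2-methylbut-3-en-2-yl)cyclohexa-2,5-dien-1-one | CC(C)=CCC=1C(=O)C(C(=O)c2ccccc2)=C(O)C(CC=C(C)C)(C(C)(C)C(=C)C=O)C=1OC
F3 | step 8 | (4R)-2-benzoyl-3-hydroxy-5-methoxy-4,6-bis(3-methylbut-2-enyl)-4-(3-formyl-2-methylbut-3-en-2-yl)cyclohexa-2,5-dien-1-one (enantiomer of 12) | CC(C)=CCC=1C(=O)C(C(=O)c2ccccc2)=C(O)[C@@](CC=C(C)C)(C(C)(C)C(=C)C=O)C=1OC
F4 | step 9 | (4S)-2-benzoyl-3-hydroxy-4-[3-(hydroxymethyl)-2-methylbut-3-en-2-yl]-5-methoxy-4,6-bis(3-methylbut-2-enyl)cyclohexa-2,5-dien-1-one | CC(C)=CCC=1C(=O)C(C(=O)c2ccccc2)=C(O)[C@](CC=C(C)C)(C(C)(C)C(=C)CO)C=1OC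
F5 | step 9 | (1R,5R)-1-benzoyl-4-methoxy-6,6-dimethyl-7-methylidene-3,5-bis(3-methylbut-2-enyl)bicyclo[3.3.1]non-3-ene-2,9-dione | CC(C)=CCC=1C(=O)[C@]2(C(=O)c3ccccc3)CC(=C)C(C)(C)[C@](CC=C(C)C)(C=1OC)C2=O
F6 | step 9 | (1R,5R)-1-benzoyl-7-(hydroxymethyl)-4-methoxy-6,6-dimethyl-3,5-bis(3-methylbut-2-enyl)bicyclo[3.3.1]non-3-ene-2,9-dione (C7 epimers) | CC(C)=CCC=1C(=O)[C@]2(C(=O)c3ccccc3)CC(CO)C(C)(C)[C@](CC=C(C)C)(C=1OC)C2=O
F7 | step 9 | (1R,5R,7S)-1-benzoyl-4-methoxy-6,6-dimethyl-3,5-bis(3-methylbut-2-enyl)-2,9-dioxobicyclo[3.3.1]non-3-ene-7-carbaldehyde (C7 epimer of 13) | CC(C)=CCC=1C(=O)[C@]2(C(=O)c3ccccc3)C[C@H](C=O)C(C)(C)[C@](CC=C(C)C)(C=1OC)C2=O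
F8 | step 10 | (1R,5R,7R)-1-benzoyl-7-(1-hydroxyprop-2-enyl)-4-methoxy-6,6-dimethyl-3,5-bis(3-methylbut-2-enyl)bicyclo[3.3.1]non-3-ene-2,9-dione (carbinol epimers) | CC(C)=CCC=1C(=O)[C@]2(C(=O)c3ccccc3)C[C@@H](C(O)C=C)C(C)(C)[C@](CC=C(C)C)(C=1OC)C2=O
F9 | step 10 | 1-[(1R,5R,7R)-1-benzoyl-4-methoxy-6,6-dimethyl-3,5-bis(3-methylbut-2-enyl)-2,9-dioxobicyclo[3.3.1]non-3-en-7-yl]prop-2-enyl acetate | CC(C)=CCC=1C(=O)[C@]2(C(=O)c3ccccc3)C[C@@H](C(OC(C)=O)C=C)C(C)(C)[C@](CC=C(C)C)(C=1OC)C2=O
F10 | step 10 | (1R,5R,7R)-1-benzoyl-4-methoxy-6,6-dimethyl-3,5-bis(3-methylbut-2-enyl)-7-(prop-2-enyl)bicyclo[3.3.1]non-3-ene-2,9-dione | CC(C)=CCC=1C(=O)[C@]2(C(=O)c3ccccc3)C[C@@H](CC=C)C(C)(C)[C@](CC=C(C)C)(C=1OC)C2=O
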